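(The data were generated by integration for an exercise, and the scatter is random.)

Slowness was what I could read: in oak and birch target stood highest at the first sample and then sank, so I asked how much of that slow loss fits into the asked time.

| flask | starting material | protic impurity | temperature | remark | time |
|---|---|---|---|---|---|
| oak | 2.1 M | 0.45 M | 41 °C | run made earlier |  |
| birch | 2.1 M | 0.45 M | 55 °C | run made earlier |  |
| noon | 1.5 M | 0.450 M | 60 °C |  | 5.0 min |
| summer | 1.5 M | 0.450 M | 35 °C |  | 5.0 min |

| oak: time / min | oak: target / % | birch: time / min | birch: target / % |
|---|---|---|---|
| 0.667 | 21.9 | 0.250 | 17.5 |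
| 1.33 | 20.6 | 0.500 | 16.7 |
| 3.00 | 13.5 | 1.33 | 10.9 |
| 8.00 | 6.2 | 3.00 | 6.5 |

(scatter of a reading: 0.5 percentage points)

- which flask leads in amount of target, in percent of the starting material charged ("all alike" within 1.5 percentage points) (noon / summer / all alike)
- how much target is there at the end, in percent of the starting material charged: noon
- how much target is there at the end, in percent of the starting material charged: summer

- percent here means starting material units held: one target counts as two
- the numbers in the tables scatter with a standard deviation of 0.5 percentage points

From first to last reading, target fell at a fractional rate of 0.172 min⁻¹ in oak and 0.360 min⁻¹ in birch. I treated this as a pseudo-first-order loss and carried it on a logarithmic line in temperature to each flask. That made 0.627 for summer and 2.34 for noon: this is the loss number, the asked time multiplied by the fractional loss rate at the flask's temperature, and its negative exponential is the share of target kept. The first readings, carried on the same line, gave starting levels of 24.1 % for summer and 16.2 % for noon, so I reckoned 12.9 % for summer and 1.55 % for noon. I doubted the noon figure, because oak spanned a loss number of 1.26 and birch 0.990, so noon lay beyond both, and oak's loss slowed from 0.207 min⁻¹ to 0.156 min⁻¹.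

The forecast, reasoning that “formation is fast and loss dominates”, named summer as leader, with 4.5 % for noon, above my figure, and 16 % for summer.

The flasks gave 4.69 % for noon and 12.9 % for summer, so summer led.

    starting material + target → side product (k = 0.0180 M⁻¹ s⁻¹, Ea = 55.0 kJ mol⁻¹)
    starting material + protic impurity → quenched substrate (k = 0.100 M⁻¹ s⁻¹, Ea = 64.0 kJ mol⁻¹)
    starting material ⇌ dormant form (K = 0.870, k = 0.0390 s⁻¹, Ea = 92.0 kJ mol⁻¹, ΔH = −33.0 kJ mol⁻¹)
    2 starting material ⇌ target (K = 0.360 M⁻¹, k = 0.0140 M⁻¹ s⁻¹, Ea = 58.0 kJ mol⁻¹, ΔH = −20.0 kJ mol⁻¹)
    (constants at 60 °C)

Noon's result against its starting level corresponds to a loss number of 1.24, not 2.34. Part of what took target down in noon was its undoing into starting material: with that undoing taken away, noon holds 20.0 % of target instead of 4.69 %. The loss number holds no charge, so a flask like summer but with 2.5 M of starting material keeps 0.627 and my 12.9 %, and that flask held 15.2 %.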